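**Plan**

- Retrosynthesis: the four methoxymethyl (MOM) ethers come off last. Ring C is opened at O1–C2 and C2–C3, C2 being a formamide acetal carbon. The resulting deoxybenzoin is cut at C4–C4a and C3–C4, C4 being carbon monoxide.
- Enabling feature: C4 is a ketone carbon lying between C4a of ring A, which is flanked by the oxygens at C5 and C8a, and the benzylic C3 that carries ring B. An aryl iodide at C4a, CO and a ring B benzylzinc therefore give the ketone under neutral conditions that leave the acid-labile 2-methylbut-3-en-2-yl group at C8, next to the C8a oxygen, alone.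
- Ring A goes back to phloroglucinol. Iodine is placed at the future C4a first; the C8 side chain then comes from an aromatic Claisen rearrangement of a prenyl ether on the oxygen that becomes O1, trapped as its acetate so that only this oxygen is later free to close ring C.
- Ring B comes from 2,4-dihydroxybenzaldehyde via the benzyl chloride and zinc insertion.
- Forward order: ring A iodide (steps 1–4), ring B benzylzinc (steps 5–8), union of the two rings through CO (step 9), then deacetylation, closure of ring C and deprotection (steps 10–12).
- The target has no stereocentre, so no stereochemistry has to be set.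

Key step: step 9

Remark on the chemistry: the enaminone 17 is drawn without double-bond geometry, since either isomer closes to the same chromone; anhydrous phloroglucinol is assumed.

**Route**

Step 1
Reactants: 1 phloroglucinol (benzene-1,3,5-triol)
Product: 2 3,5-bis(methoxymethoxy)phenol
Conditions: MOMCl (2.0 equiv), K2CO3, acetone, 0 °C → rt
Reagents that add atoms: chloromethyl methyl ether (MOMCl), COCCl
Why: Williamson-type O-alkylation of the threefold symmetric triol with two equivalents of a hard electrophile is statistical, so the bis-ether should be the main fraction, separable by chromatography from the mono- and tris-ethers, the mono-ether being resubmitted.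

Step 2
Reactants: 2 3,5-bis(methoxymethoxy)phenol
Product: 3 2-iodo-3,5-bis(methoxymethoxy)phenol
Conditions: NIS (1.0 equiv), CH2Cl2, −78 → −20 °C, dark
Reagents that add atoms: N-iodosuccinimide (NIS), O=C1CCC(=O)N1I
Why: Electrophilic aromatic iodination should take place at one of the two equivalent positions ortho to the free hydroxyl, which are less crowded than C4 between the two MOM ethers and can receive iodine from NIS hydrogen-bonded to the phenol in the non-polar solvent.

Step 3
Reactants: 3 2-iodo-3,5-bis(methoxymethoxy)phenol; 4 1-bromo-3-methylbut-2-ene (prenyl bromide)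
Product: 5 2-iodo-1,5-bis(methoxymethoxy)-3-[(3-methylbut-2-en-1-yl)oxy]benzene
Conditions: K2CO3, acetone, 50 °C
Reagents that add atoms: none
Why: Williamson ether synthesis, the potassium phenoxide displacing bromide from the primary allylic halide at oxygen (SN2), the standard entry to aryl prenyl ethers.

Step 4
Reactants: 5 2-iodo-1,5-bis(methoxymethoxy)-3-[(3-methylbut-2-en-1-yl)oxy]benzene
Product: 7 2-iodo-3,5-bis(methoxymethoxy)-6-(2-methylbut-3-en-2-yl)phenyl acetate, via rearranged iodophenol 6 (not isolated)
Conditions: Ac2O, NaOAc, PhNEt2, 170 °C, sealed tube, argon, dark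
Reagents that add atoms: acetic anhydride, CC(=O)OC(C)=O
Why: Aromatic Claisen rearrangement, whose [3,3]-sigmatropic shift can only go to the one free ortho carbon and delivers the allyl unit inverted as the 2-methylbut-3-en-2-yl group next to the former ether oxygen, while acetylation in the same flask takes the hindered phenol 6 out of abnormal Claisen and ring-closing pathways and marks this oxygen as the one that will close ring C.

Step 5
Reactants: 8 2,4-dihydroxybenzaldehyde
Product: 9 2,4-bis(methoxymethoxy)benzaldehyde
Conditions: MOMCl (3 equiv), K2CO3, acetone, reflux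
Reagents that add atoms: chloromethyl methyl ether (MOMCl), COCCl
Why: Williamson-type O-alkylation of both phenols, heating with excess reagent being needed because the 2-hydroxyl is hydrogen-bonded to the aldehyde.

Step 6
Reactants: 9 2,4-bis(methoxymethoxy)benzaldehyde
Product: 10 [2,4-bis(methoxymethoxy)phenyl]methanol
Conditions: NaBH4, MeOH, 0 °C
Reagents that add atoms: none
Why: Borohydride reduction of the aryl aldehyde to the benzyl alcohol, to which MOM ethers are inert.

Step 7
Reactants: 10 [2,4-bis(methoxymethoxy)phenyl]methanol
Product: 12 1-(chloromethyl)-2,4-bis(methoxymethoxy)benzene, via benzyl mesylate 11 (not isolated)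
Conditions: MsCl, i-Pr2NEt, CH2Cl2, 0 °C → rt; cold NaHCO3 wash, used at once
Reagents that add atoms: methanesulfonyl chloride (MsCl), CS(=O)(=O)Cl
Why: Sulfonylation followed by in situ displacement, the mesylate of so electron-rich a benzyl alcohol being replaced by the chloride set free from MsCl under basic conditions that spare the MOM ethers.

Step 8
Reactants: 12 1-(chloromethyl)-2,4-bis(methoxymethoxy)benzene
Product: 13 [2,4-bis(methoxymethoxy)benzyl]zinc chloride (THF solution, titrated)
Conditions: Zn dust (activated with BrCH2CH2Br, TMSCl), LiCl, THF, 0 → 25 °C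
Reagents that add atoms: zinc, [Zn]
Why: Direct insertion of zinc metal into the benzylic C–Cl bond, LiCl taking the organozinc off the metal surface so that insertion should outrun Wurtz-type homocoupling.

Step 9
Reactants: 7 2-iodo-3,5-bis(methoxymethoxy)-6-(2-methylbut-3-en-2-yl)phenyl acetate; 13 [2,4-bis(methoxymethoxy)benzyl]zinc chloride; 14 carbon monoxide
Product: 15 2-{[2,4-bis(methoxymethoxy)phenyl]acetyl}-3,5-bis(methoxymethoxy)-6-(2-methylbut-3-en-2-yl)phenyl acetate
Conditions: Pd(PPh3)4 (5 mol %), CO (3 bar), THF, 45 °C, slow addition of 13 (1.5 equiv)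
Reagents that add atoms: none
Why: Zerovalent palladium adds oxidatively to the C–I bond of 7 to give an arylpalladium iodide of divalent palladium, and migratory insertion of CO turns it into the aroylpalladium species, which is favoured because it moves the metal one atom away from the two ortho oxygen substituents. Transmetalation with the benzylzinc chloride 13 and reductive elimination then form the C3–C4 bond beside the new C4–C4a bond and return zerovalent palladium. The closest known reaction type is the carbonylative Negishi coupling of aryl iodides with benzyl- and alkylzinc halides under CO. No ring is closed and no stereocentre is formed. The selectivity needed is CO insertion before benzyl transfer (ketone, not diarylmethane), which the crowded aryl–palladium bond, the CO pressure and the slow addition of 13 should secure, while the iodine placed in step 2 fixes the site of acylation. The medium is neutral, so the acetate, the MOM ethers and the acid-sensitive tertiary allyl group should pass unchanged.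

Step 10
Reactants: 15 2-{[2,4-bis(methoxymethoxy)phenyl]acetyl}-3,5-bis(methoxymethoxy)-6-(2-methylbut-3-en-2-yl)phenyl acetate
Product: 16 2-[2,4-bis(methoxymethoxy)phenyl]-1-[2-hydroxy-4,6-bis(methoxymethoxy)-3-(2-methylbut-3-en-2-yl)phenyl]ethan-1-one
Conditions: K2CO3, MeOH, 0 °C
Reagents that add atoms: none
Why: Methanolysis (transesterification) of the aryl acetate frees only the oxygen destined to become O1 and, in the protic medium, should outrun enolate acyl transfer of the Baker–Venkataraman type.

Step 11
Reactants: 16 2-[2,4-bis(methoxymethoxy)phenyl]-1-[2-hydroxy-4,6-bis(methoxymethoxy)-3-(2-methylbut-3-en-2-yl)phenyl]ethan-1-one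
Product: 18 3-[2,4-bis(methoxymethoxy)phenyl]-5,7-bis(methoxymethoxy)-8-(2-methylbut-3-en-2-yl)-4H-chromen-4-one, via enaminone 17 (not isolated)
Conditions: Me2NCH(OMe)2 (DMF-DMA, 3 equiv), toluene, 90 °C
Reagents that add atoms: N,N-dimethylformamide dimethyl acetal, COC(OC)N(C)C
Why: Condensation of the formamide acetal with the doubly activated methylene gives the enaminone, and addition of the ortho phenol to its β-carbon with loss of dimethylamine (6-endo addition–elimination) closes ring C, the established one-carbon route from 2-hydroxydeoxybenzoins to isoflavones.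

Step 12
Reactants: 18 3-[2,4-bis(methoxymethoxy)phenyl]-5,7-bis(methoxymethoxy)-8-(2-methylbut-3-en-2-yl)-4H-chromen-4-one
Product: 19 3-(2,4-dihydroxyphenyl)-5,7-dihydroxy-8-(2-methylbut-3-en-2-yl)-4H-chromen-4-one
Conditions: HCl (1 M), MeOH–THF, 40 °C
Reagents that add atoms: none
Why: Acid-catalysed acetal exchange with methanol removes the four MOM ethers under conditions too mild to protonate the monosubstituted vinyl group or the ring carbon bearing the tertiary allyl group, so neither cyclisation onto the 7-hydroxyl nor dealkylation is expected.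

**Compound list**

1 | phloroglucinol (benzene-1,3,5-triol) | Oc1cc(O)cc(O)c1 | starting material
2 | 3,5-bis(methoxymethoxy)phenol | COCOc1cc(O)cc(OCOC)c1 | intermediate
3 | 2-iodo-3,5-bis(methoxymethoxy)phenol | COCOc1cc(O)c(I)c(OCOC)c1 | intermediate
4 | 1-bromo-3-methylbut-2-ene (prenyl bromide) | CC(C)=CCBr | starting material
5 | 2-iodo-1,5-bis(methoxymethoxy)-3-[(3-methylbut-2-en-1-yl)oxy]benzene | CC(C)=CCOc1cc(OCOC)cc(OCOC)c1I | intermediate
6 | 2-iodo-3,5-bis(methoxymethoxy)-6-(2-methylbut-3-en-2-yl)phenol (formed in the flask in step 4) | C=CC(C)(C)c1c(O)c(I)c(OCOC)cc1OCOC | intermediate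
7 | 2-iodo-3,5-bis(methoxymethoxy)-6-(2-methylbut-3-en-2-yl)phenyl acetate | C=CC(C)(C)c1c(OC(C)=O)c(I)c(OCOC)cc1OCOC | intermediate
8 | 2,4-dihydroxybenzaldehyde | O=Cc1ccc(O)cc1O | starting material
9 | 2,4-bis(methoxymethoxy)benzaldehyde | COCOc1ccc(C=O)c(OCOC)c1 | intermediate
10 | [2,4-bis(methoxymethoxy)phenyl]methanol | COCOc1ccc(CO)c(OCOC)c1 | intermediate
11 | [2,4-bis(methoxymethoxy)phenyl]methyl methanesulfonate (formed in the flask in step 7) | COCOc1ccc(COS(C)(=O)=O)c(OCOC)c1 | intermediate
12 | 1-(chloromethyl)-2,4-bis(methoxymethoxy)benzene | COCOc1ccc(CCl)c(OCOC)c1 | intermediate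
13 | [2,4-bis(methoxymethoxy)benzyl]zinc chloride | COCOc1ccc(C[Zn]Cl)c(OCOC)c1 | intermediate
14 | carbon monoxide | [C-]#[O+] | starting material
15 | 2-{[2,4-bis(methoxymethoxy)phenyl]acetyl}-3,5-bis(methoxymethoxy)-6-(2-methylbut-3-en-2-yl)phenyl acetate | C=CC(C)(C)c1c(OC(C)=O)c(C(=O)Cc2ccc(OCOC)cc2OCOC)c(OCOC)cc1OCOC | intermediate
16 | 2-[2,4-bis(methoxymethoxy)phenyl]-1-[2-hydroxy-4,6-bis(methoxymethoxy)-3-(2-methylbut-3-en-2-yl)phenyl]ethan-1-one | C=CC(C)(C)c1c(O)c(C(=O)Cc2ccc(OCOC)cc2OCOC)c(OCOC)cc1OCOC | intermediate
17 | 2-[2,4-bis(methoxymethoxy)phenyl]-3-(dimethylamino)-1-[2-hydroxy-4,6-bis(methoxymethoxy)-3-(2-methylbut-3-en-2-yl)phenyl]prop-2-en-1-one (formed in the flask in step 11) | C=CC(C)(C)c1c(O)c(C(=O)C(=CN(C)C)c2ccc(OCOC)cc2OCOC)c(OCOC)cc1OCOC | intermediate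
18 | 3-[2,4-bis(methoxymethoxy)phenyl]-5,7-bis(methoxymethoxy)-8-(2-methylbut-3-en-2-yl)-4H-chromen-4-one | C=CC(C)(C)c1c(OCOC)cc(OCOC)c2c(=O)c(-c3ccc(OCOC)cc3OCOC)coc12 | intermediate
19 | 3-(2,4-dihydroxyphenyl)-5,7-dihydroxy-8-(2-methylbut-3-en-2-yl)-4H-chromen-4-one | C=CC(C)(C)c1c(O)cc(O)c2c(=O)c(-c3ccc(O)cc3O)coc12 | target

**Step count and risks**

Total step count: 12. Longest linear sequence: 8 steps (steps 1–4 and 9–12; the ring B branch, steps 5–8 and 9–12, is equally long).

Steps most likely to fail:

Step 9. The benzyl group may be transferred to the arylpalladium species before CO has inserted, the zinc reagent may homocouple, or it may add to the aryl acetate. In the fallback, CO insertion and benzyl transfer are separated, so that no organometallic is present while CO inserts. Setting out from 7, thiocarbonylation with ethanethiol (Pd(OAc)2, PPh3, CO, EtSH, NaOAc, THF, 60 °C) should give S-ethyl 2-(acetyloxy)-4,6-bis(methoxymethoxy)-3-(2-methylbut-3-en-2-yl)benzenecarbothioate F1. Fukuyama coupling of this thioester with the benzylzinc chloride 13 (PdCl2(PPh3)2, THF–toluene, rt) then comes back to the route at 15. C4 still comes from CO and the same two bonds are formed.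

Step 4. The C–I bond may not survive the thermal step, the allyl unit may migrate toward the iodine-bearing carbon and on to C4, or the prenyl group may be lost as isoprene. In the fallback the order is inverted so that no C–I bond is heated. Setting out from 2, prenylation (prenyl bromide 4, K2CO3, acetone) gives 1,3-bis(methoxymethoxy)-5-[(3-methylbut-2-en-1-yl)oxy]benzene F2. Claisen rearrangement with acetate trapping (Ac2O, NaOAc, PhNEt2, 170 °C) gives 3,5-bis(methoxymethoxy)-2-(2-methylbut-3-en-2-yl)phenyl acetate F3, and methanolysis (K2CO3, MeOH) frees 3,5-bis(methoxymethoxy)-2-(2-methylbut-3-en-2-yl)phenol F4. Iodination with NIS in CH2Cl2 at −78 °C should then go to the remaining position ortho to the hydroxyl, C4 being shielded by the MOM ether that the tertiary alkyl group pushes toward it. This gives the iodophenol 6, here isolated, and acetylation (Ac2O, Et3N, DMAP, CH2Cl2) comes back to the route at 7.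

Step 2. Iodination may occur at C4 between the two MOM ethers, or twice. In the fallback the position is fixed by directed metalation instead of electrophilic substitution. Setting out from 2, carbamoylation (ClCONEt2, K2CO3, MeCN, reflux) gives 3,5-bis(methoxymethoxy)phenyl N,N-diethylcarbamate F5. Ortho-lithiation (s-BuLi, TMEDA, THF, −78 °C) should be steered between the carbamate, the strongest oxygen-based directing group, and its neighbouring MOM ether; quenching with I2 at −78 °C then gives 2-iodo-3,5-bis(methoxymethoxy)phenyl N,N-diethylcarbamate F6. Hydrolysis (KOH, EtOH–H2O, reflux) comes back to the route at 3.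

**Further compounds**

F1 | step 9 | S-ethyl 2-(acetyloxy)-4,6-bis(methoxymethoxy)-3-(2-methylbut-3-en-2-yl)benzenecarbothioate | C=CC(C)(C)c1c(OC(C)=O)c(C(=O)SCC)c(OCOC)cc1OCOC
F2 | step 4 | 1,3-bis(methoxymethoxy)-5-[(3-methylbut-2-en-1-yl)oxy]benzene | CC(C)=CCOc1cc(OCOC)cc(OCOC)c1
F3 | step 4 | 3,5-bis(methoxymethoxy)-2-(2-methylbut-3-en-2-yl)phenyl acetate | C=CC(C)(C)c1c(OC(C)=O)cc(OCOC)cc1OCOC
F4 | step 4 | 3,5-bis(methoxymethoxy)-2-(2-methylbut-3-en-2-yl)phenol | C=CC(C)(C)c1c(O)cc(OCOC)cc1OCOC
F5 | step 2 | 3,5-bis(methoxymethoxy)phenyl N,N-diethylcarbamate | CCN(CC)C(=O)Oc1cc(OCOC)cc(OCOC)c1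
F6 | step 2 | 2-iodo-3,5-bis(methoxymethoxy)phenyl N,N-diethylcarbamate | CCN(CC)C(=O)Oc1cc(OCOC)cc(OCOC)c1I
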